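**Retrosynthetic overview**
1. The CH2 bridge is cut at both ring-C–CH2 bonds. This gives 6-ethyl-4-hydroxy-5-methylpyran-2-one (nucleophilic at C3), one carbon from [CH2=NMe2]I, and the C-prenylated (S)-acylphloroglucinol, which reacts at its last free ring carbon.
2. The prenyl group is removed to (S)-2-methyl-1-(2,4,6-trihydroxyphenyl)butan-1-one, which has two equivalent free ring carbons for C-alkylation with prenyl bromide.
3. The strategy rests on the benzene ring, which has oxygen on C2, C4 and C6 and the 2-methylbutanoyl group on C1. This alternate oxidation pattern is that of a folded four-carbonyl chain, so the ring is opened between the acyl-bearing carbon and a neighbouring C–OH to methyl (S)-8-methyl-3,5,7-trioxodecanoate (chain C6 closes onto ester C1). The stereocentre is bought in (S)-2-methylbutanoic acid and lies outside the enolised array.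
4. The triketo ester comes from the N-methoxy-N-methylamide of the acid and the trianion of methyl 3,5-dioxohexanoate. The pyranone comes from methyl 3-oxopentanoate dianion and N-methoxy-N-methylpropanamide, followed by lactonisation.
5. Ring order: benzene ring (step 4); pyranone ring made separately (step 7); the two rings are joined in step 8 without further ring formation.

Key step: step 4

Assumption: the stereocentre is (S) as read from the SMILES. Compounds 6, 7 and 14 are drawn as keto forms although they are largely enolised, C4 of 14 is a racemic enolisable centre that becomes sp2 in step 7, and 16 is present in the flask as its hydroiodide.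

**Step 1**
Reactants: 1 (S)-2-methylbutanoic acid
Product: 3 (S)-N-methoxy-N,2-dimethylbutanamide, via acyl imidazolide 2 (not isolated)
Conditions: CDI (1.1 equiv), CH2Cl2, 0 °C to rt; then MeNH(OMe)·HCl (1.2 equiv), rt
Reagents that add atoms: N,O-dimethylhydroxylamine hydrochloride, CNOC.Cl; 1,1'-carbonyldiimidazole, O=C(n1ccnc1)n1ccnc1 (supplies only the imidazolyl group of intermediate 2)
Why: Acyl imidazolide formation and aminolysis (CDI amide coupling) run under near-neutral conditions at or below room temperature, so the α-stereocentre of 1 should be carried into the amide without enolisation and no new stereocentre is formed.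

**Step 2**
Reactants: 4 methyl acetoacetate; 5 N-methoxy-N-methylacetamide
Product: 6 methyl 3,5-dioxohexanoate
Conditions: 4 (1.2 equiv), NaH, THF, 0 °C; n-BuLi, 0 °C; 5 (1.0 equiv), −78 to 0 °C; cold 1 M HCl
Reagents that add atoms: none
Why: The acetoacetate dianion is acylated at its terminal γ-carbanion by the N-methoxy-N-methylamide (Weinreb ketone synthesis), and the chelated tetrahedral adduct persists until the acidic quench, so over-addition is prevented.

**Step 3**
Reactants: 6 methyl 3,5-dioxohexanoate; 3 (S)-N-methoxy-N,2-dimethylbutanamide
Product: 7 methyl (S)-8-methyl-3,5,7-trioxodecanoate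
Conditions: 6 (1.25 equiv), LiN(iPr)2 (3.1 equiv per 6), THF, −78 to 0 °C; 3 (1.0 equiv), −78 to −20 °C; poured into cold aq HCl (pH 3), rapid extraction, used without delay
Reagents that add atoms: none
Why: The trianion of 6 reacts at its last-formed, most nucleophilic terminal carbanion (C6) with the amide in a Weinreb-type acylation that stops at the ketone stage, and the low temperature should keep proton transfer from the hindered α-C–H of 3 slower than carbonyl addition so that the (S)-centre is retained.

**Step 4**
Reactants: 7 methyl (S)-8-methyl-3,5,7-trioxodecanoate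
Product: 9 (S)-2-methyl-1-(2,4,6-trihydroxyphenyl)butan-1-one, via cyclic triketone 8 (not isolated)
Conditions: KOH (5 equiv), dry MeOH, N2, 0 °C to rt; then 1 M HCl
Reagents that add atoms: none
Why: Excess methanolic base converts the C5/C7 β-diketone end of 7 into its enolate, whose central carbon C6 adds to the ester carbonyl C1 and expels methoxide (intramolecular Claisen, that is Dieckmann-type, condensation) to give cyclic triketone 8, which tautomerises at once to arene 9 and is held as its phenoxide, making the closure irreversible. The closest known reaction type is the base-mediated Claisen cyclisation of 3,5,7-trioxoalkanoate esters to acylphloroglucinols, the laboratory counterpart of chalcone-synthase-type polyketide folding. The one ring formed, the carbocycle C1–C6, closes by the new C1–C6 bond in a 6-exo-trig acyl substitution, which is geometrically favoured for either canonical form of the enolate. No stereocentre is created, and the existing C8 centre sits next to a carbonyl that is tied up in the C5–C7 enolate and later in the phenoxide-conjugated aryl ketone, so it should not be deprotonated. The step needs chemoselectivity for C6-to-C1 Claisen closure over C2-to-C7 aldol closure (which would give a resorcylate) and over O-acyl lactonisation to a 4-hydroxypyran-2-one. Full enolisation of the C5/C7 unit by strong non-aqueous base removes C7 as an electrophile and avoids saponification to a carboxylate that could only close by aldol, the α-branch next to C7 further hinders the aldol mode, and any pyranone formed is reopened by methoxide and drained to the arene.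

**Step 5**
Reactants: 9 (S)-2-methyl-1-(2,4,6-trihydroxyphenyl)butan-1-one; 10 1-bromo-3-methylbut-2-ene
Product: 11 (S)-2-methyl-1-[2,4,6-trihydroxy-3-(3-methylbut-2-en-1-yl)phenyl]butan-1-one
Conditions: 10 (0.9 equiv), 10% aq KOH, N2, 0 °C; then 1 M HCl; unreacted 9 recycled
Reagents that add atoms: none
Why: In aqueous alkali the phloroglucinol phenoxide reacts as a carbon nucleophile (ambident-phenoxide C-alkylation, SN2 on the allylic bromide) at one of its two equivalent free ring carbons, a deficit of bromide limits double alkylation, and the stereocentre is untouched.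

**Step 6**
Reactants: 12 methyl 3-oxopentanoate; 13 N-methoxy-N-methylpropanamide
Product: 14 methyl 4-methyl-3,5-dioxoheptanoate
Conditions: 12 (1.2 equiv), NaH, THF, 0 °C; n-BuLi, 0 °C; 13 (1.0 equiv), −78 to 0 °C; cold 1 M HCl
Reagents that add atoms: none
Why: The β-keto ester dianion is acylated at its γ-carbanion (C4) by the N-methoxy-N-methylamide (Weinreb ketone synthesis), giving the 4-methyl-3,5-diketo ester as a racemic, largely enolised compound whose C4 centre is flattened in the next step.

**Step 7**
Reactants: 14 methyl 4-methyl-3,5-dioxoheptanoate
Product: 15 6-ethyl-4-hydroxy-5-methyl-2H-pyran-2-one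
Conditions: DBU (1.5 equiv), toluene, reflux; then 1 M HCl
Reagents that add atoms: none
Why: Base-promoted enolisation of the C5 ketone and attack of the enol oxygen on the ester (lactonisation of a 3,5-dioxo ester, 6-exo-trig) with loss of methanol should give the 4-hydroxypyran-2-one, driven by formation of its stable conjugated enolate.

**Step 8**
Reactants: 15 6-ethyl-4-hydroxy-5-methyl-2H-pyran-2-one; 11 (S)-2-methyl-1-[2,4,6-trihydroxy-3-(3-methylbut-2-en-1-yl)phenyl]butan-1-one
Product: 18 (S)-6-ethyl-4-hydroxy-5-methyl-3-{[2,4,6-trihydroxy-3-(2-methylbutanoyl)-5-(3-methylbut-2-en-1-yl)phenyl]methyl}-2H-pyran-2-one, via Mannich base 16 (not isolated), via methylidene pyrandione 17 (not isolated)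
Conditions: 15, [CH2=NMe2]I (1.0 equiv), CHCl3, rt; then 11 (1.0 equiv), 50 °C
Reagents that add atoms: dimethylmethylideneammonium iodide, C=[N+](C)C.[I-]
Why: A Mannich reaction at the nucleophilic C3 of 15 gives 16, which on warming loses dimethylamine to the methylidene pyrandione 17 (an ortho-quinone-methide-type acceptor) that is captured in a Friedel–Crafts-type conjugate addition by the single unsubstituted ring carbon of 11; forming 16 fully before 11 is added suppresses homodimers, and the stereocentre and prenyl group are not involved.

**Compound list**
1 | (S)-2-methylbutanoic acid | OC(=O)[C@@H](C)CC | starting material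
2 | (S)-1-(1H-imidazol-1-yl)-2-methylbutan-1-one | O=C([C@@H](C)CC)n1ccnc1 | intermediate (not isolated)
3 | (S)-N-methoxy-N,2-dimethylbutanamide | CON(C)C(=O)[C@@H](C)CC | intermediate
4 | methyl acetoacetate | COC(=O)CC(C)=O | starting material
5 | N-methoxy-N-methylacetamide | CC(=O)N(C)OC | starting material
6 | methyl 3,5-dioxohexanoate | COC(=O)CC(=O)CC(C)=O | intermediate
7 | methyl (S)-8-methyl-3,5,7-trioxodecanoate | COC(=O)CC(=O)CC(=O)CC(=O)[C@@H](C)CC | intermediate
8 | 2-[(S)-2-methylbutanoyl]cyclohexane-1,3,5-trione | O=C([C@@H](C)CC)C1C(=O)CC(=O)CC1=O | intermediate (not isolated)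
9 | (S)-2-methyl-1-(2,4,6-trihydroxyphenyl)butan-1-one | O=C([C@@H](C)CC)c1c(O)cc(O)cc1O | intermediate
10 | 1-bromo-3-methylbut-2-ene | CC(C)=CCBr | starting material
11 | (S)-2-methyl-1-[2,4,6-trihydroxy-3-(3-methylbut-2-en-1-yl)phenyl]butan-1-one | O=C([C@@H](C)CC)c1c(O)cc(O)c(CC=C(C)C)c1O | intermediate
12 | methyl 3-oxopentanoate | CCC(=O)CC(=O)OC | starting material
13 | N-methoxy-N-methylpropanamide | CCC(=O)N(C)OC | starting material
14 | methyl 4-methyl-3,5-dioxoheptanoate (racemic) | CCC(=O)C(C)C(=O)CC(=O)OC | intermediate
15 | 6-ethyl-4-hydroxy-5-methyl-2H-pyran-2-one | CCc1oc(=O)cc(O)c1C | intermediate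
16 | 3-[(dimethylamino)methyl]-6-ethyl-4-hydroxy-5-methyl-2H-pyran-2-one | CCc1oc(=O)c(CN(C)C)c(O)c1C | intermediate (not isolated)
17 | 6-ethyl-5-methyl-3-methylidene-2H-pyran-2,4(3H)-dione | CCC1=C(C)C(=O)C(=C)C(=O)O1 | intermediate (not isolated)
18 | (S)-6-ethyl-4-hydroxy-5-methyl-3-{[2,4,6-trihydroxy-3-(2-methylbutanoyl)-5-(3-methylbut-2-en-1-yl)phenyl]methyl}-2H-pyran-2-one | CCc1oc(=O)c(Cc2c(O)c(CC=C(C)C)c(O)c(C(=O)[C@@H](C)CC)c2O)c(O)c1C | target

**Step count**
Total: 8 steps. Longest linear sequence: 5 steps (step 1 or 2, then 3, 4, 5, 8); the pyranone branch (steps 6, 7) joins at step 8.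

**Steps most likely to fail**

Step 3. Two processes threaten it. The strongly basic trianion may take the α-proton of amide 3 instead of adding to its carbonyl, which erodes the configuration and returns both partners. The free triketo ester may also close in an uncontrolled mode during quench and purification. The fallback masks the ester end as a dioxinone and uses a less basic dianion. It sets out from 3. Commercial 2,2,6-trimethyl-4H-1,3-dioxin-4-one is C-acetylated through its lithium dienolate (LiN(SiMe3)2, THF, −78 °C; acetyl chloride) to 2,2-dimethyl-6-(2-oxopropyl)-4H-1,3-dioxin-4-one F1. The dianion of F1 (LiN(iPr)2, 2.2 equiv, THF, −78 °C) is acylated at its terminal methyl by 3 to give 2,2-dimethyl-6-[(5S)-5-methyl-2,4-dioxoheptyl]-4H-1,3-dioxin-4-one F2. Heating F2 in toluene with methanol at about 105 °C expels acetone by retro-[4+2] cleavage, and the acylketene is trapped by methanol. This rejoins the route at 7, which is taken crude into step 4.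

Step 4. The chain may close by the aldol mode (C2 onto C7) to a resorcylate, lactonise through oxygen, or be cut by retro-Claisen attack of methoxide, so that little arene of the wanted type forms. The fallback gives up ring construction and acylates a preformed ring. It sets out from 1, which is converted with (COCl)2 and catalytic DMF in CH2Cl2 to (S)-2-methylbutanoyl chloride F3. Friedel–Crafts acylation of commercial benzene-1,3,5-triol with F3 (AlCl3, CH2Cl2/nitrobenzene, 0 °C to rt, kept cold to limit enolisation of the acylium precursor) rejoins the route at 9.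

Step 5. Over-alkylation to bis-C-prenyl and dearomatised geminal diprenyl products, together with competing O-alkylation, may leave the mono-C-prenyl compound as a minor component. The fallback delivers the prenyl group intramolecularly. It sets out from 9, whose non-chelated 4-OH is etherified with 3-chloro-3-methylbut-1-yne (K2CO3, KI, catalytic CuI, acetone, rt) to (S)-1-[2,6-dihydroxy-4-(2-methylbut-3-yn-2-yloxy)phenyl]-2-methylbutan-1-one F4. Semihydrogenation of the alkyne (H2, Pd/CaCO3 poisoned with Pb(OAc)2, quinoline, EtOAc) gives (S)-1-[2,6-dihydroxy-4-(2-methylbut-3-en-2-yloxy)phenyl]-2-methylbutan-1-one F5. Heating F5 in N,N-diethylaniline at about 110 °C brings about an aromatic Claisen rearrangement to the ortho ring carbon (either one, they are equivalent), and tautomerisation rejoins the route at 11.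

**Further compounds**
F1 | step 3 | 2,2-dimethyl-6-(2-oxopropyl)-4H-1,3-dioxin-4-one | CC(=O)CC1=CC(=O)OC(C)(C)O1
F2 | step 3 | 2,2-dimethyl-6-[(5S)-5-methyl-2,4-dioxoheptyl]-4H-1,3-dioxin-4-one | O=C([C@@H](C)CC)CC(=O)CC1=CC(=O)OC(C)(C)O1
F3 | step 4 | (S)-2-methylbutanoyl chloride | O=C(Cl)[C@@H](C)CC
F4 | step 5 | (S)-1-[2,6-dihydroxy-4-(2-methylbut-3-yn-2-yloxy)phenyl]-2-methylbutan-1-one | O=C([C@@H](C)CC)c1c(O)cc(OC(C)(C)C#C)cc1O
F5 | step 5 | (S)-1-[2,6-dihydroxy-4-(2-methylbut-3-en-2-yloxy)phenyl]-2-methylbutan-1-one | O=C([C@@H](C)CC)c1c(O)cc(OC(C)(C)C=C)cc1O
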